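## Structural features

The target is a 2,3-trans flavanonol: a trioxygenated benzene ring (ring A) fused to a dihydropyran-4-one (ring C) that carries a 4-hydroxyphenyl group (ring B) on C2 and a hydroxyl on C3, with a 1-(4-hydroxyphenyl)ethyl group on C6 of ring A. There are three stereocentres, all R. C2 and C3 are neighbours on ring C, whereas the exocyclic methine C-alpha on C6 is insulated from them by the arene and must be brought in enantiopure. Ring A has oxygens on C5, C7 and C8a alternating with carbons; C6 lies between the C5 and C7 oxygens, which both end as phenols, while the oxygen para to C6 is the ring oxygen O1. The real difficulty is twofold: a doubly benzylic stereocentre wedged between two ortho oxygens on a very electron-rich ring, and telling the para oxygen from its two look-alike neighbours. Fragile points are the α-hydroxy ketone (C3 epimerisation, oxidation to the flavonol), the benzylic C2–O1 ether (chalcone opening in base, ionisation in acid helped by ring B), the free phenols, and C-alpha, which ipso-protonation of ring A could cleave or scramble while the ring is not yet deactivated by the C4 carbonyl. The key step uses the alternating pattern: a four-carbon vinylketene holding C4a, C5 with its oxygen, C6 with C-alpha, and C7 is joined to a two-carbon ynol ether that supplies C8 and the oxygen-bearing C8a, so the silyl-tagged oxygen lands para to C6 by mechanism.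

## Logic of the disconnections

28 ⇒ 27. The four O–benzyl bonds are cut. One neutral hydrogenolysis frees all phenols without acid or base, which the α-hydroxy ketone and C2 would not tolerate. 27 has no acidic phenol and can be made under acylating conditions. The forward step must spare the C2–O1 benzylic ether, the ketone and the aryl–C-alpha bonds.

27 ⇒ 24. C4–C4a is cut (retro-Friedel–Crafts acylation). It is the one ring-C bond whose formation creates no stereocentre and which the electron-rich ring A makes easy. The bicyclic ketone becomes an open-chain acid with C2 and C3 already fixed, and because O5 and O7 carry the same group in 24 the two carbons ortho to O1 are equivalent. The forward step needs a carboxyl activation that masks the free 2-hydroxyl in passing and does not ionise the benzylic C–O bond.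

24 ⇒ 19 + 22 (through 23). O1–C2 is cut, with the ester hydrolysis behind it. This separates ring A with C-alpha from a three-carbon unit with ring B and derives both ring-C stereocentres from an epoxide (C3 retained, C2 by inversion). It is the largest simplification of the plan. It demands that only the oxygen para to C6 is free in 19 and that the opening is clean SN2 at the benzylic carbon.

22 ⇒ 21 ⇒ 20. The two oxirane C–O bonds, then the C=C bond, are cut. The stereocentres come from a reagent-controlled oxygen transfer to a planar (E)-alkene that is one olefination from an aldehyde. The forward steps need high E-selectivity, high face selectivity and buffered conditions, since 22 is acid-labile.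

19 ⇒ 18 ⇒ 17 ⇒ 16. Only oxygen–protecting-group bonds change: O1–Si, the O–benzyl bonds on O5 and O7, and O5–tert-butyl. The tert-butyl ether that serves the ring synthesis would not survive the acidic acylation and would make the two ortho carbons different; exchanging it for benzyl while O1 stays silylated makes 19 locally symmetric. This leads back to 16, whose three oxygens are all different (free, tert-butyl, silyl). The acid cleavage must spare the aryl silyl ether and neither alkylate nor dealkylate the ring; fluoride must be the only reagent that frees O1.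

16 ⇒ 8 + 11. C7–C8, C4a–C8a and C6–C7 are cut, which dismantles ring A. The cut removes the ring and its substitution problem together: 8 holds C-alpha, C6, C5 with its oxygen, C4a and C7, and 11 holds C8 and C8a with the tagged oxygen. The forward step must open 8 thermally without losing the tert-butyl group, and the cycloaddition must be regioselective.

11 ⇒ 9 (through 10). The O–Si bond is cut, then the ester C–O bond. The two-carbon ynolate is reached from a commodity ester. Silylation must occur at oxygen, not carbon.

8 ⇒ 4 + 5 (through 6 and 7). The two bonds made by ketene–alkyne cycloaddition are cut: C5–C6, which persists, and the bond from the carbonyl carbon (later C7) to the alkyne CH (later C4a), which the key step breaks again. The four-membered ring reduces to an acid and a two-carbon ynol ether. The ketene must be trapped faster than it dimerises and below the decomposition temperature of 5.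

4 ⇒ 3 ⇒ 1 + 2. The C-alpha–aryl bond is cut (conjugate addition), then the ester. The only stereocentre of this half comes from a catalytic asymmetric addition to a simple enoate. The forward step must deliver high ee, which crystallisation of 4 can raise.

## Other disconnections considered

Alternative 1: The C3–O and C4–O bonds are cut together: the ketol is traced to the cis-3,4-diol A1 and this to the 2-aryl-2H-chromene A2 (C2 arranged as in the target, formally S because the ranking changes).
- Forward step: catalytic OsO4 with N-methylmorpholine N-oxide would add to C3=C4 anti to the C2 aryl group; the C4 carbinol of A1 would then be oxidised (MnO2 or DDQ) and the benzyl ethers removed.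
- In favour: the 2,3-trans relationship comes from a dependable substrate-controlled syn addition, no acid-mediated acylation is needed, and the α-hydroxy ketone exists for one step only. On control of C3 this plan is the equal of the chosen one, and on mildness of the ring-C chemistry it is the better.
- Against: all chirality of ring C rests on C2 of A2, an allylic, doubly activated benzylic ether that can racemise through the ring-opened quinone methide or the flavylium ion. A1 is a leucoanthocyanidin-type carbinol that ionises easily with this ring A. Ring A itself is left unsolved, so O1 differentiation and C-alpha would still need something like 19.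
- Comparison: structurally it addresses ring C only; mechanistically it trades an acid-sensitive acylation for an ionisation-prone diol; in steps it is longer by two redox operations.

Alternative 2: C4–C4a of the tetra-O-benzyl flavanonol A3 is cut.
- Forward step: the acid is activated with trifluoroacetic anhydride and acylates ring A ortho to O1; identical groups on O5 and O7 make either ortho carbon give the same ketone.
- In favour: one bond closes ring C with both stereocentres in place, and there is no regiochemistry. On this bond the plan is exactly the equal of the chosen one, which ends with the same closure (A3 is the same compound as 27).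
- Difference: taken as the strategic step, this closure suggests a symmetric phloroglucinol-derived ring A, which labels O1 by symmetry at no cost. That is better than the chosen plan in step count for the label.
- Against: C-alpha must then be attached enantioselectively at the hindered carbon between two ortho oxygens, by asymmetric hydroarylation or hydrogenation whose selectivity there is uncertain. The chosen plan spends extra steps to take C-alpha from a conjugate addition of established reliability and the label from the mechanism. Both plans share the acid sensitivity of the benzylic ether.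

Alternative 3: C8–C8a and C4a–C5 are cut, so ring A is assembled onto a finished ring C.
- Forward step: diene A5 (arylethyl group on C2) would add to sulfonyl dihydropyranone A6, the CH2 terminus bonding to the carbon next to the ring oxygen and the ketene acetal carbon to the sulfonyl-bearing carbon; loss of benzenesulfinic acid and methanol would aromatise to A4.
- In favour: ring A appears with free 5- and 7-hydroxyls and O1 already in place, so neither oxygen differentiation nor protecting-group exchange on ring A arises. That is better than the chosen plan on this point. The regiochemistry is electronically matched and the plan is highly convergent.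
- Against: A5 has a fully substituted ketene acetal terminus and a bulky secondary benzylic group on C2, which should slow a bimolecular [4+2]. A6 is a sensitive β-alkoxy enone whose C3 is α to the ketone and whose C2 can leave by retro-oxa-Michael opening, so both ring-C stereocentres face the cycloaddition and elimination conditions. Enantiopure A6 and A5 are each multi-step tasks.
- Comparison: structurally it is the most direct; mechanistically a hindered intermolecular cycloaddition is set against an intramolecular pericyclic cascade; step economy is expected to be about equal.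

Key step: step 5

Assumption: 5 and the L-fructose-derived epoxidation ketone are taken as purchasable, and 5 is handled below about 30 °C because it fragments to ketene and isobutene on warming.

Structure check: no atom or descriptor of the planned precursor and product needs correcting. S in 3–8 and 12–15 and R from 16 onward describe the same arrangement at C-alpha; the letter changes because the neighbouring ring carbon gains rank once it is an oxygen-flanked arene carbon.

Design changes: (R)-BINAP is required for the S ester. The tert-butyl ether of 8 is kept only as a temporary label for O5 and is exchanged for benzyl directly after the key step (steps 6 and 7).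

## Steps

Step 1
Reactants: 1 ethyl (2E)-but-2-enoate; 2 [4-(benzyloxy)phenyl]boronic acid
Product: 3 ethyl (3S)-3-[4-(benzyloxy)phenyl]butanoate
Conditions: [Rh(C7H8)2]BF4 (1 mol %, C7H8 = norbornadiene), (R)-BINAP (1.1 mol %), Et3N (1 equiv), 1,4-dioxane/H2O 10:1, 30 °C
Reagents that add atoms: none
Why: Rhodium-catalysed asymmetric 1,4-addition of an arylboronic acid to an enoate (Hayashi–Miyaura reaction); the aryl–rhodium–BINAP species inserts the (E)-crotonate on the enantioface chosen by the ligand, and (R)-BINAP is the enantiomer that should give the S ester; water protonates the rhodium enolate.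

Step 2
Reactants: 3 ethyl (3S)-3-[4-(benzyloxy)phenyl]butanoate
Product: 4 (3S)-3-[4-(benzyloxy)phenyl]butanoic acid
Conditions: LiOH·H2O, THF/MeOH/H2O, rt; aq. HCl; recrystallisation
Reagents that add atoms: lithium hydroxide, [Li+].[OH-]
Why: Saponification; C-alpha is β to the carboxyl group and cannot epimerise, and crystallisation of the acid can raise the enantiomeric purity.

Step 3
Reactants: 4 (3S)-3-[4-(benzyloxy)phenyl]butanoic acid; 5 tert-butoxyethyne
Product: 8 4-{(1S)-1-[4-(benzyloxy)phenyl]ethyl}-3-tert-butoxycyclobut-2-en-1-one (both C4 epimers), via acid chloride 6 (not isolated), via ketene 7 (not isolated)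
Conditions: (COCl)2, cat. DMF, CH2Cl2, 0 °C to rt, volatiles stripped; then slow addition to 5 (2 equiv), Et3N (1.3 equiv), Et2O, 0 °C to rt
Reagents that add atoms: none
Why: Dehydrochlorination gives the aldoketene, which is trapped as it forms by the electron-rich ynol ether in a regioselective ketene–alkyne [2+2] cycloaddition (carbonyl carbon to the alkyne CH, α-carbon to the alkoxy carbon), the standard entry to 3-alkoxycyclobutenones; the C4 epimers do not matter because that carbon becomes sp2.

Step 4
Reactants: 9 ethyl bromoacetate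
Product: 11 (triisopropylsilyloxy)ethyne, via lithium ethynolate 10 (not isolated)
Conditions: LiN(SiMe3)2, THF, −78 °C; t-BuLi (2.1 equiv), −78 to 0 °C; i-Pr3SiOSO2CF3, −78 °C to rt; pentane extraction, short-path distillation
Reagents that add atoms: triisopropylsilyl trifluoromethanesulfonate, CC(C)[Si](OS(=O)(=O)C(F)(F)F)(C(C)C)C(C)C
Why: Ynolate synthesis by ester-dianion fragmentation (enolisation of the α-bromo ester, bromine–lithium exchange, loss of lithium ethoxide) followed by O-silylation, the usual route to triisopropylsilyl ynol ethers; the hard triflate and the bulk at silicon favour oxygen over carbon.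

Step 5
Reactants: 8 4-{(1S)-1-[4-(benzyloxy)phenyl]ethyl}-3-tert-butoxycyclobut-2-en-1-one; 11 (triisopropylsilyloxy)ethyne
Product: 16 2-{(1R)-1-[4-(benzyloxy)phenyl]ethyl}-3-tert-butoxy-5-(triisopropylsilyloxy)phenol, via vinylketene 12 (not isolated), via vinylcyclobutenone 13 (not isolated), via dienylketene 14 (not isolated), via cyclohexadienone 15 (not isolated)
Conditions: 11 (2 equiv), toluene (0.4 M), 2,6-di-tert-butyl-4-methylpyridine (5 mol %), sealed tube, 80 °C then 110 °C
Reagents that add atoms: none
Why: This is the strain-release benzannulation of a cyclobutenone with a silyl ynol ether (Danheiser benzannulation), a known reaction type. Heating opens 8 by a four-electron conrotatory electrocyclic reaction to vinylketene 12, in which C6 already carries C-alpha and C5 the tert-butoxy group. The ketene is electrophilic at its central carbon (C7) and the ynol ether nucleophilic at its CH carbon, so the [2+2] cycloaddition joins C7 to C8 and C4a to C8a and gives 13 with one regiochemistry. Ring strain drives a second four-electron opening to dienylketene 14, whose six-electron disrotatory electrocyclisation forms C6–C7 and closes ring A as a six-membered carbocycle (15); enolisation makes the ring aromatic and the sequence irreversible. No stereocentre is created, since the sp3 ring carbons of 8 and 15 become sp2, and C-alpha is a spectator that is never α to a carbonyl. The only selectivity needed is regiochemical, the silyloxy carbon para to C6, and the oxygen-controlled polarity of both partners secures it. Likely diversions ([1,5]-hydrogen shift in 12 when the side chain turns inward, acylation of the product phenol by 12) would cost yield but not ee, and excess 11 and a trace of hindered base hold them back.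

Step 6
Reactants: 16 2-{(1R)-1-[4-(benzyloxy)phenyl]ethyl}-3-tert-butoxy-5-(triisopropylsilyloxy)phenol
Product: 17 2-{(1R)-1-[4-(benzyloxy)phenyl]ethyl}-5-(triisopropylsilyloxy)benzene-1,3-diol
Conditions: CF3CO2H (10 equiv), Et3SiH (3 equiv), CH2Cl2, 0 °C, short reaction time, cold aqueous quench
Reagents that add atoms: none
Why: Acidolysis of an aryl tert-butyl ether by ionisation at the tertiary carbon; the aryl triisopropylsilyl ether and the benzyl ether withstand brief cold trifluoroacetic acid, and the silane reduces the tert-butyl cation before it can alkylate the ring.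

Step 7
Reactants: 17 2-{(1R)-1-[4-(benzyloxy)phenyl]ethyl}-5-(triisopropylsilyloxy)benzene-1,3-diol
Product: 18 {3,5-bis(benzyloxy)-4-[(1R)-1-[4-(benzyloxy)phenyl]ethyl]phenoxy}tri(propan-2-yl)silane
Conditions: BnBr (2.5 equiv), K2CO3 (3 equiv), Bu4NI (cat.), DMF, rt
Reagents that add atoms: benzyl bromide, BrCc1ccccc1
Why: Williamson etherification of both phenols; in a dipolar aprotic solvent the phenoxides react at oxygen rather than at ring carbon, and the aryl silyl ether is stable to carbonate at room temperature.

Step 8
Reactants: 18 {3,5-bis(benzyloxy)-4-[(1R)-1-[4-(benzyloxy)phenyl]ethyl]phenoxy}tri(propan-2-yl)silane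
Product: 19 3,5-bis(benzyloxy)-4-{(1R)-1-[4-(benzyloxy)phenyl]ethyl}phenol
Conditions: Bu4NF (1.1 equiv), AcOH (1.1 equiv), THF, 0 °C
Reagents that add atoms: none
Why: Fluoride cleavage of the aryl silyl ether, driven by the Si–F bond and buffered by acetic acid; the only free oxygen is now the one para to C6.

Step 9
Reactants: 20 4-(benzyloxy)benzaldehyde
Product: 21 methyl (2E)-3-[4-(benzyloxy)phenyl]prop-2-enoate
Conditions: (MeO)2P(O)CH2CO2Me, NaH, THF, 0 °C to rt
Reagents that add atoms: trimethyl phosphonoacetate, COC(=O)CP(=O)(OC)OC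
Why: Horner–Wadsworth–Emmons olefination; the stabilised phosphonate anion gives the (E)-cinnamate needed for a trans epoxide.

Step 10
Reactants: 21 methyl (2E)-3-[4-(benzyloxy)phenyl]prop-2-enoate
Product: 22 methyl (2R,3S)-3-[4-(benzyloxy)phenyl]oxirane-2-carboxylate
Conditions: L-fructose-derived diacetate ketone (ester-type Shi catalyst, enantiomeric series, 25 mol %), KHSO5 (as 2KHSO5·KHSO4·K2SO4, 5 equiv), NaHCO3, Bu4NHSO4 (cat.), MeCN/aq. disodium EDTA (C10H14N2Na2O8), 0 °C
Reagents that add atoms: potassium peroxymonosulfate, [K+].[O-]S(=O)(=O)OO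
Why: Shi epoxidation of an (E)-cinnamate by a chiral dioxirane formed in situ; oxygen is delivered to one enantioface through the spiro transition state, and since the D-fructose-derived catalyst leads to the (2S,3R) series with (E)-cinnamates, its enantiomer is used to set C2 (R) and C3 (S); the bicarbonate buffer protects the acid-labile aryl glycidate.

Step 11
Reactants: 19 3,5-bis(benzyloxy)-4-{(1R)-1-[4-(benzyloxy)phenyl]ethyl}phenol; 22 methyl (2R,3S)-3-[4-(benzyloxy)phenyl]oxirane-2-carboxylate
Product: 24 (2R,3R)-3-{3,5-bis(benzyloxy)-4-[(1R)-1-[4-(benzyloxy)phenyl]ethyl]phenoxy}-3-[4-(benzyloxy)phenyl]-2-hydroxypropanoic acid, via methyl ester 23 (not isolated)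
Conditions: 22 (1.3 equiv), Cs2CO3 (0.2 equiv), DMF, 45 °C; then LiOH, THF/H2O, 0 °C; aq. HCl to pH 3
Reagents that add atoms: lithium hydroxide, [Li+].[OH-]
Why: Base-catalysed anti opening of a 3-arylglycidate by a phenoxide at the benzylic carbon (SN2), a known mode for aryl oxide and aryl thiolate nucleophiles; C3 is inverted (S to R) and C2 untouched, giving the anti hydroxy ester that maps onto the 2,3-trans flavanonol; the alkoxide formed deprotonates the next phenol, so carbonate is catalytic, and cold saponification then frees the acid.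

Step 12
Reactants: 24 (2R,3R)-3-{3,5-bis(benzyloxy)-4-[(1R)-1-[4-(benzyloxy)phenyl]ethyl]phenoxy}-3-[4-(benzyloxy)phenyl]-2-hydroxypropanoic acid
Product: 27 (2R,3R)-5,7-bis(benzyloxy)-2-[4-(benzyloxy)phenyl]-6-{(1R)-1-[4-(benzyloxy)phenyl]ethyl}-3-hydroxy-2,3-dihydro-4H-chromen-4-one, via mixed anhydride 25 (not isolated), via trifluoroacetate 26 (not isolated)
Conditions: (CF3CO)2O (3 equiv), CH2Cl2, 0 °C to rt; volatiles removed; MeOH, rt
Reagents that add atoms: none
Why: Intramolecular Friedel–Crafts acylation through the mixed trifluoroacetic anhydride, closing the six-membered ring C at the carbon ortho to O1; the phloroglucinol-type ring should react without added Lewis acid, the 2-hydroxyl is masked in the same flask as its trifluoroacetate and freed by methanolysis of 26, and identical groups on O5 and O7 make the two ortho carbons equivalent, so one ketone results with C2 and C3 untouched.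

Step 13
Reactants: 27 (2R,3R)-5,7-bis(benzyloxy)-2-[4-(benzyloxy)phenyl]-6-{(1R)-1-[4-(benzyloxy)phenyl]ethyl}-3-hydroxy-2,3-dihydro-4H-chromen-4-one
Product: 28 (2R,3R)-3,5,7-trihydroxy-2-(4-hydroxyphenyl)-6-[(1R)-1-(4-hydroxyphenyl)ethyl]-2,3-dihydro-4H-chromen-4-one
Conditions: H2 (1 atm), 10% Pd/C, EtOAc/MeOH, rt
Reagents that add atoms: none
Why: Hydrogenolysis of four aryl benzyl ethers over palladium; under neutral conditions at low pressure the C4 ketone, the ring C2–O1 ether and the aryl–C-alpha bonds are expected to survive, as is usual for benzyl-protected flavanonols, and no stereocentre is involved.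

## Compound list

1 | ethyl (2E)-but-2-enoate | C/C=C/C(=O)OCC | starting material
2 | [4-(benzyloxy)phenyl]boronic acid | OB(O)c1ccc(OCc2ccccc2)cc1 | starting material
3 | ethyl (3S)-3-[4-(benzyloxy)phenyl]butanoate | CCOC(=O)C[C@H](C)c1ccc(OCc2ccccc2)cc1 | intermediate
4 | (3S)-3-[4-(benzyloxy)phenyl]butanoic acid | OC(=O)C[C@H](C)c1ccc(OCc2ccccc2)cc1 | intermediate
5 | tert-butoxyethyne | C#COC(C)(C)C | starting material
6 | (3S)-3-[4-(benzyloxy)phenyl]butanoyl chloride | ClC(=O)C[C@H](C)c1ccc(OCc2ccccc2)cc1 | intermediate (not isolated)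
7 | (3S)-3-[4-(benzyloxy)phenyl]but-1-en-1-one (ketene) | O=C=C[C@H](C)c1ccc(OCc2ccccc2)cc1 | intermediate (not isolated)
8 | 4-{(1S)-1-[4-(benzyloxy)phenyl]ethyl}-3-tert-butoxycyclobut-2-en-1-one (C4 epimers) | O=C1C=C(OC(C)(C)C)C1[C@H](C)c1ccc(OCc2ccccc2)cc1 | intermediate
9 | ethyl bromoacetate | CCOC(=O)CBr | starting material
10 | lithium ethynolate | [Li+].[O-]C#C | intermediate (not isolated)
11 | (triisopropylsilyloxy)ethyne | C#CO[Si](C(C)C)(C(C)C)C(C)C | intermediate
12 | (5S)-5-[4-(benzyloxy)phenyl]-3-tert-butoxyhexa-1,3-dien-1-one (vinylketene) | O=C=CC(OC(C)(C)C)=C[C@H](C)c1ccc(OCc2ccccc2)cc1 | intermediate (not isolated)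
13 | 4-{(3S)-3-[4-(benzyloxy)phenyl]-1-tert-butoxybut-1-en-1-yl}-3-(triisopropylsilyloxy)cyclobut-2-en-1-one | O=C1C=C(O[Si](C(C)C)(C(C)C)C(C)C)C1C(OC(C)(C)C)=C[C@H](C)c1ccc(OCc2ccccc2)cc1 | intermediate (not isolated)
14 | (7S)-7-[4-(benzyloxy)phenyl]-5-tert-butoxy-3-(triisopropylsilyloxy)octa-1,3,5-trien-1-one (dienylketene) | O=C=CC(O[Si](C(C)C)(C(C)C)C(C)C)=CC(OC(C)(C)C)=C[C@H](C)c1ccc(OCc2ccccc2)cc1 | intermediate (not isolated)
15 | 6-{(1S)-1-[4-(benzyloxy)phenyl]ethyl}-5-tert-butoxy-3-(triisopropylsilyloxy)cyclohexa-2,4-dien-1-one | O=C1C=C(O[Si](C(C)C)(C(C)C)C(C)C)C=C(OC(C)(C)C)C1[C@H](C)c1ccc(OCc2ccccc2)cc1 | intermediate (not isolated)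
16 | 2-{(1R)-1-[4-(benzyloxy)phenyl]ethyl}-3-tert-butoxy-5-(triisopropylsilyloxy)phenol | C[C@H](c1ccc(OCc2ccccc2)cc1)c1c(O)cc(O[Si](C(C)C)(C(C)C)C(C)C)cc1OC(C)(C)C | intermediate
17 | 2-{(1R)-1-[4-(benzyloxy)phenyl]ethyl}-5-(triisopropylsilyloxy)benzene-1,3-diol | C[C@H](c1ccc(OCc2ccccc2)cc1)c1c(O)cc(O[Si](C(C)C)(C(C)C)C(C)C)cc1O | intermediate
18 | {3,5-bis(benzyloxy)-4-[(1R)-1-[4-(benzyloxy)phenyl]ethyl]phenoxy}tri(propan-2-yl)silane | C[C@H](c1ccc(OCc2ccccc2)cc1)c1c(OCc2ccccc2)cc(O[Si](C(C)C)(C(C)C)C(C)C)cc1OCc1ccccc1 | intermediate
19 | 3,5-bis(benzyloxy)-4-{(1R)-1-[4-(benzyloxy)phenyl]ethyl}phenol | C[C@H](c1ccc(OCc2ccccc2)cc1)c1c(OCc2ccccc2)cc(O)cc1OCc1ccccc1 | intermediate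
20 | 4-(benzyloxy)benzaldehyde | O=Cc1ccc(OCc2ccccc2)cc1 | starting material
21 | methyl (2E)-3-[4-(benzyloxy)phenyl]prop-2-enoate | COC(=O)/C=C/c1ccc(OCc2ccccc2)cc1 | intermediate
22 | methyl (2R,3S)-3-[4-(benzyloxy)phenyl]oxirane-2-carboxylate | COC(=O)[C@@H]1O[C@H]1c1ccc(OCc2ccccc2)cc1 | intermediate
23 | methyl (2R,3R)-3-{3,5-bis(benzyloxy)-4-[(1R)-1-[4-(benzyloxy)phenyl]ethyl]phenoxy}-3-[4-(benzyloxy)phenyl]-2-hydroxypropanoate | COC(=O)[C@H](O)[C@@H](c1ccc(OCc2ccccc2)cc1)Oc1cc(OCc2ccccc2)c([C@H](C)c2ccc(OCc3ccccc3)cc2)c(OCc2ccccc2)c1 | intermediate (not isolated)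
24 | (2R,3R)-3-{3,5-bis(benzyloxy)-4-[(1R)-1-[4-(benzyloxy)phenyl]ethyl]phenoxy}-3-[4-(benzyloxy)phenyl]-2-hydroxypropanoic acid | OC(=O)[C@H](O)[C@@H](c1ccc(OCc2ccccc2)cc1)Oc1cc(OCc2ccccc2)c([C@H](C)c2ccc(OCc3ccccc3)cc2)c(OCc2ccccc2)c1 | intermediate
25 | mixed anhydride of trifluoroacetic acid with the 2-O-trifluoroacetyl derivative of 24 | O=C(OC(=O)C(F)(F)F)[C@H](OC(=O)C(F)(F)F)[C@@H](c1ccc(OCc2ccccc2)cc1)Oc1cc(OCc2ccccc2)c([C@H](C)c2ccc(OCc3ccccc3)cc2)c(OCc2ccccc2)c1 | intermediate (not isolated)
26 | 3-O-trifluoroacetyl derivative of 27 | C[C@H](c1ccc(OCc2ccccc2)cc1)c1c(OCc2ccccc2)cc2c(c1OCc1ccccc1)C(=O)[C@H](OC(=O)C(F)(F)F)[C@@H](c1ccc(OCc3ccccc3)cc1)O2 | intermediate (not isolated)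
27 | (2R,3R)-5,7-bis(benzyloxy)-2-[4-(benzyloxy)phenyl]-6-{(1R)-1-[4-(benzyloxy)phenyl]ethyl}-3-hydroxy-2,3-dihydro-4H-chromen-4-one | C[C@H](c1ccc(OCc2ccccc2)cc1)c1c(OCc2ccccc2)cc2c(c1OCc1ccccc1)C(=O)[C@H](O)[C@@H](c1ccc(OCc3ccccc3)cc1)O2 | intermediate
28 | (2R,3R)-3,5,7-trihydroxy-2-(4-hydroxyphenyl)-6-[(1R)-1-(4-hydroxyphenyl)ethyl]-2,3-dihydro-4H-chromen-4-one | C[C@H](c1ccc(O)cc1)c1c(O)cc2c(c1O)C(=O)[C@H](O)[C@@H](c1ccc(O)cc1)O2 | target

## Step count and least certain steps

Total: 13 steps. Longest linear sequence: 10 steps (steps 1, 2, 3, 5, 6, 7, 8, 11, 12, 13); steps 4 and 9–10 are side branches.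

Step 5 (key step). The 3-alkoxycyclobutenone is stabilised as a vinylogous ester and may open only at temperatures where the tert-butyl enol ether loses isobutene, the silyl ynol ether rearranges to a silylketene, or the vinylketene is diverted by hydrogen shift or by acylating the product phenol. Fallback: ring A is not built but bought, and C-alpha is attached to it. The fallback sets out from 20 and returns at 18. Wittig methylenation of 20 (Ph3P=CH2, THF) gives 1-(benzyloxy)-4-ethenylbenzene F1. Separately, 3,5-bis(benzyloxy)phenol F2 is silylated (i-Pr3SiCl, imidazole) to [3,5-bis(benzyloxy)phenoxy]tri(propan-2-yl)silane F3, and this is brominated between the two benzyloxy groups (NBS, MeCN, 0 °C) to [3,5-bis(benzyloxy)-4-bromophenoxy]tri(propan-2-yl)silane F4. Enantioselective Markovnikov hydroarylation of F1 with F4 under copper hydride/palladium dual catalysis (Cu(OAc)2 with the DTBM-SEGPHOS enantiomer that leads to the R product, [PdCl(C9H9)]2 (C9H9 = cinnamyl) with BrettPhos, Me(MeO)2SiH, NaOSiMe3, THF) would give 18. Here O1 is labelled by symmetry and the hindered coupling becomes the uncertain point.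

Step 4. Silylation of the unhindered ynolate at carbon (giving a silylketene), self-condensation of the bromo enolate before the exchange, and loss of the volatile, heat-sensitive alkyne on isolation are the likely failures. Fallback: the alkyne carbon is blocked by a traceless silyl group. The fallback sets out from 8 and returns at 17. Ethynyl(trimethyl)silane F5 is lithiated (n-BuLi) and oxidised with lithium tert-butyl peroxide to lithium 2-(trimethylsilyl)ethynolate F6, which is O-silylated (i-Pr3SiCl) to trimethyl{[tri(propan-2-yl)silyl]oxyethynyl}silane F7, a fully substituted and more robust ynol ether. Benzannulation of 8 with F7 under the step 5 conditions should give 2-{(1R)-1-[4-(benzyloxy)phenyl]ethyl}-3-tert-butoxy-5-(triisopropylsilyloxy)-6-(trimethylsilyl)phenol F8. The step 6 conditions then remove the tert-butyl group and the aryl–SiMe3 group (ipso-protodesilylation) together, giving 17.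

Step 11. The 4-benzyloxyphenyl group stabilises positive charge at the benzylic carbon, so ion-pair opening with partial retention (leading to the 2,3-cis series) may compete with clean inversion; oligomerisation through the product alkoxide is a second risk. Fallback: the order of bond formation is reversed, C4–C4a first and O1–C2 last. It sets out from 19 and returns at 27. Acetylation ortho to the hydroxyl (Ac2O, BF3·OEt2) gives 1-{4,6-bis(benzyloxy)-5-[(1R)-1-[4-(benzyloxy)phenyl]ethyl]-2-hydroxyphenyl}ethan-1-one F9, protected (MOMCl, i-Pr2NEt) as its methoxymethyl ether F10. Claisen–Schmidt condensation with 20 (KOH, EtOH) gives the (E)-chalcone F11. Juliá–Colonna epoxidation (poly-L-leucine, urea·H2O2, DBU, THF) gives the (2R,3S)-epoxy ketone F12. HCl in MeOH removes the acetal, and the phenol opens the epoxide at the benzylic carbon with inversion to give 27; trans is also the thermodynamically preferred arrangement.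

Step 12. Under acid the benzylic C–O bond may ionise or the phenol may be expelled by β-elimination, ring A may be protonated at C6 with loss of C-alpha, or the hindered α-trifluoroacetoxy acyl donor may react sluggishly. Fallback: anionic ring closure (Parham-type cyclisation). It sets out from 19 and returns at 27. Bromination of 19 (NBS, CH2Cl2, −20 °C) gives 3,5-bis(benzyloxy)-4-{(1R)-1-[4-(benzyloxy)phenyl]ethyl}-2-bromophenol F13. Opening of 22 as in step 11, without the hydrolysis, gives methyl (2R,3R)-3-{3,5-bis(benzyloxy)-4-[(1R)-1-[4-(benzyloxy)phenyl]ethyl]-2-bromophenoxy}-3-[4-(benzyloxy)phenyl]-2-hydroxypropanoate F14. Deprotonation of the hydroxyl (NaH) and bromine–lithium exchange (t-BuLi, THF, −78 °C) let the aryllithium acylate itself on the ester, giving 27 after work-up.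

## Further compounds

F1 | step 5 | 1-(benzyloxy)-4-ethenylbenzene | C=Cc1ccc(OCc2ccccc2)cc1
F2 | step 5 | 3,5-bis(benzyloxy)phenol | Oc1cc(OCc2ccccc2)cc(OCc2ccccc2)c1
F3 | step 5 | [3,5-bis(benzyloxy)phenoxy]tri(propan-2-yl)silane | CC(C)[Si](Oc1cc(OCc2ccccc2)cc(OCc2ccccc2)c1)(C(C)C)C(C)C
F4 | step 5 | [3,5-bis(benzyloxy)-4-bromophenoxy]tri(propan-2-yl)silane | CC(C)[Si](Oc1cc(OCc2ccccc2)c(Br)c(OCc2ccccc2)c1)(C(C)C)C(C)C
F5 | step 4 | ethynyl(trimethyl)silane | C[Si](C)(C)C#C
F6 | step 4 | lithium 2-(trimethylsilyl)ethynolate | [Li+].[O-]C#C[Si](C)(C)C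
F7 | step 4 | trimethyl{[tri(propan-2-yl)silyl]oxyethynyl}silane | C[Si](C)(C)C#CO[Si](C(C)C)(C(C)C)C(C)C
F8 | step 4 | 2-{(1R)-1-[4-(benzyloxy)phenyl]ethyl}-3-tert-butoxy-5-(triisopropylsilyloxy)-6-(trimethylsilyl)phenol | C[C@H](c1ccc(OCc2ccccc2)cc1)c1c(O)c([Si](C)(C)C)c(O[Si](C(C)C)(C(C)C)C(C)C)cc1OC(C)(C)C
F9 | step 11 | 1-{4,6-bis(benzyloxy)-5-[(1R)-1-[4-(benzyloxy)phenyl]ethyl]-2-hydroxyphenyl}ethan-1-one | CC(=O)c1c(O)cc(OCc2ccccc2)c([C@H](C)c2ccc(OCc3ccccc3)cc2)c1OCc1ccccc1
F10 | step 11 | 1-{4,6-bis(benzyloxy)-5-[(1R)-1-[4-(benzyloxy)phenyl]ethyl]-2-(methoxymethoxy)phenyl}ethan-1-one | CC(=O)c1c(OCOC)cc(OCc2ccccc2)c([C@H](C)c2ccc(OCc3ccccc3)cc2)c1OCc1ccccc1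
F11 | step 11 | (2E)-1-{4,6-bis(benzyloxy)-5-[(1R)-1-[4-(benzyloxy)phenyl]ethyl]-2-(methoxymethoxy)phenyl}-3-[4-(benzyloxy)phenyl]prop-2-en-1-one | O=C(/C=C/c1ccc(OCc2ccccc2)cc1)c1c(OCOC)cc(OCc2ccccc2)c([C@H](C)c2ccc(OCc3ccccc3)cc2)c1OCc1ccccc1
F12 | step 11 | {(2R,3S)-3-[4-(benzyloxy)phenyl]oxiran-2-yl}{4,6-bis(benzyloxy)-5-[(1R)-1-[4-(benzyloxy)phenyl]ethyl]-2-(methoxymethoxy)phenyl}methanone | O=C([C@@H]1O[C@H]1c1ccc(OCc2ccccc2)cc1)c1c(OCOC)cc(OCc2ccccc2)c([C@H](C)c2ccc(OCc3ccccc3)cc2)c1OCc1ccccc1
F13 | step 12 | 3,5-bis(benzyloxy)-4-{(1R)-1-[4-(benzyloxy)phenyl]ethyl}-2-bromophenol | C[C@H](c1ccc(OCc2ccccc2)cc1)c1c(OCc2ccccc2)cc(O)c(Br)c1OCc1ccccc1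
F14 | step 12 | methyl (2R,3R)-3-{3,5-bis(benzyloxy)-4-[(1R)-1-[4-(benzyloxy)phenyl]ethyl]-2-bromophenoxy}-3-[4-(benzyloxy)phenyl]-2-hydroxypropanoate | COC(=O)[C@H](O)[C@@H](c1ccc(OCc2ccccc2)cc1)Oc1cc(OCc2ccccc2)c([C@H](C)c2ccc(OCc3ccccc3)cc2)c(OCc2ccccc2)c1Br
A1 | alternative 1 | (2R,3S,4S)-5,7-bis(benzyloxy)-2-[4-(benzyloxy)phenyl]-6-{(1R)-1-[4-(benzyloxy)phenyl]ethyl}-3,4-dihydro-2H-chromene-3,4-diol | C[C@H](c1ccc(OCc2ccccc2)cc1)c1c(OCc2ccccc2)cc2c(c1OCc1ccccc1)[C@H](O)[C@H](O)[C@@H](c1ccc(OCc3ccccc3)cc1)O2
A2 | alternative 1 | (2S)-5,7-bis(benzyloxy)-2-[4-(benzyloxy)phenyl]-6-{(1R)-1-[4-(benzyloxy)phenyl]ethyl}-2H-chromene | C[C@H](c1ccc(OCc2ccccc2)cc1)c1c(OCc2ccccc2)cc2c(c1OCc1ccccc1)C=C[C@@H](c1ccc(OCc3ccccc3)cc1)O2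
A3 | alternative 2 | (2R,3R)-5,7-bis(benzyloxy)-2-[4-(benzyloxy)phenyl]-6-{(1R)-1-[4-(benzyloxy)phenyl]ethyl}-3-hydroxy-2,3-dihydro-4H-chromen-4-one | C[C@H](c1ccc(OCc2ccccc2)cc1)c1c(OCc2ccccc2)cc2c(c1OCc1ccccc1)C(=O)[C@H](O)[C@@H](c1ccc(OCc3ccccc3)cc1)O2
A4 | alternative 3 | (2R,3R)-2-[4-(benzyloxy)phenyl]-6-{(1R)-1-[4-(benzyloxy)phenyl]ethyl}-3-(tert-butyldimethylsilyloxy)-5,7-dihydroxy-2,3-dihydro-4H-chromen-4-one | C[C@H](c1ccc(OCc2ccccc2)cc1)c1c(O)cc2c(c1O)C(=O)[C@H](O[Si](C)(C)C(C)(C)C)[C@@H](c1ccc(OCc3ccccc3)cc1)O2
A5 | alternative 3 | 2-{(1R)-1-[4-(benzyloxy)phenyl]ethyl}-1-methoxy-1,3-bis(trimethylsilyloxy)buta-1,3-diene | COC(O[Si](C)(C)C)=C([C@H](C)c1ccc(OCc2ccccc2)cc1)C(O[Si](C)(C)C)=C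
A6 | alternative 3 | (2R,3R)-2-[4-(benzyloxy)phenyl]-3-(tert-butyldimethylsilyloxy)-5-(phenylsulfonyl)-2,3-dihydro-4H-pyran-4-one | O=C1[C@H](O[Si](C)(C)C(C)(C)C)[C@@H](c2ccc(OCc3ccccc3)cc2)OC=C1S(=O)(=O)c1ccccc1
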